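**Plan**

- Hydrindane numbering: C1 (=CHCH3), C2 (OAc), C3, C3a, C4 (=CH2), C5 (O‑acyl), C6 (OH), C7 (i‑Pr), C7a; β is the face of H‑3a.
- Cuts, in retrosynthetic order: the C5 ester and C2 acetate; C1–C2 of the five‑membered ring (ynal plus methyl); then, in one operation, C3a–C4 and C5–C6 of the six‑membered ring, leaving a cyclopent‑2‑enone aldehyde and an alkoxyallene; finally C7–C7a (Ireland–Claisen).
- Enabling feature: in the cyclohexane ring, C4(=CH2)–C5(OR)–C6(OH) is a 2‑substituted γ‑alkoxyallyl carbinol, and C3a is β (through C3) to the oxygenated C2. The central and oxygenated carbons of an alkoxyallene can therefore bridge an enone β‑carbon (C3a) and an aldehyde carbon (C6) through an allylnickel enolate.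
- Forward: chiral‑pool cyclopentenol → Claisen acid → enone aldehyde → annulation builds the cyclohexane on a temporary cyclopentenone (trans fusion) → α‑ketol cleavage opens C1–C2 → alkyne/aldehyde → nickel alkylative cyclisation re‑closes the five‑membered ring with the Z‑ethylidene → acetate, ester, desilylation.
- Stereochemistry: C7a by suprafacial transfer from the carbinol of the cyclopentenol; C7 by Z‑ketene acetal/boat; C3a by anti addition to the enone; C6 and C5 by the closed chair allyl transfer; C2 by metallacycle geometry then Mitsunobu inversion; both alkene geometries by syn carbometalation.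

Key step: step 9

Remark: the starting materials and all reagents are taken as commercial; in step 9 the silane is assumed to cap O‑6 and deliver the C3 hydrogen, as in related nickel/silane reductive couplings.

**Step 1**
Reactants: 1 (1R,4S)-cis-4-acetoxycyclopent-2-en-1-ol
Product: 2 (1S,4R)-4-[(tert-butyldimethylsilyl)oxy]cyclopent-2-en-1-yl acetate
Conditions: TBSCl, imidazole, DMF, 0 °C → rt
Reagents that add atoms: tert-butyldimethylsilyl chloride, CC(C)(C)[Si](C)(C)Cl
Why: Imidazole‑promoted silylation of the only free hydroxyl; no stereocentre is affected.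

**Step 2**
Reactants: 2 (1S,4R)-4-[(tert-butyldimethylsilyl)oxy]cyclopent-2-en-1-yl acetate
Product: 3 (1S,4R)-4-[(tert-butyldimethylsilyl)oxy]cyclopent-2-en-1-ol
Conditions: K2CO3 (cat.), MeOH, 0 °C
Reagents that add atoms: none
Why: Base‑catalysed transesterification (methanolysis) removes the acetate while the TBS ether is stable, freeing the (1S)‑carbinol that will carry the acyl group for the Claisen step.

**Step 3**
Reactants: 3 (1S,4R)-4-[(tert-butyldimethylsilyl)oxy]cyclopent-2-en-1-ol; 4 3-methylbutanoyl chloride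
Product: 5 (1S,4R)-4-[(tert-butyldimethylsilyl)oxy]cyclopent-2-en-1-yl 3-methylbutanoate
Conditions: pyridine, DMAP (cat.), CH2Cl2, 0 °C → rt
Reagents that add atoms: none
Why: DMAP‑catalysed acylation of a secondary allylic alcohol with an acid chloride; no stereocentre is affected.

**Step 4**
Reactants: 5 (1S,4R)-4-[(tert-butyldimethylsilyl)oxy]cyclopent-2-en-1-yl 3-methylbutanoate
Product: 8 (2S)-2-[(1R,5R)-5-[(tert-butyldimethylsilyl)oxy]cyclopent-2-en-1-yl]-3-methylbutanoic acid, via silyl ketene acetal 6 (not isolated), via trimethylsilyl ester 7 (not isolated)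
Conditions: LDA, THF–DMPU (4:1), −78 °C; TMSCl, −78 °C → rt, then 60 °C; dilute aq. HCl work‑up
Reagents that add atoms: chlorotrimethylsilane, C[Si](C)(C)Cl (silyl group of 6 and 7 only, lost on work‑up)
Why: Ireland–Claisen rearrangement in which the (Z)‑silyl ketene acetal formed in THF–DMPU rearranges suprafacially on the ring face that carried the ester oxygen (fixing the future C7a by chirality transfer from the carbinol carbon) through a boat transition state that turns the ketene acetal carbon and the isopropyl group away from the ring and its cis OTBS group (fixing the future C7, syn).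

**Step 5**
Reactants: 8 (2S)-2-[(1R,5R)-5-[(tert-butyldimethylsilyl)oxy]cyclopent-2-en-1-yl]-3-methylbutanoic acid
Product: 9 (2S)-2-[(1R,5R)-5-[(tert-butyldimethylsilyl)oxy]cyclopent-2-en-1-yl]-3-methylbutan-1-ol
Conditions: LiAlH4, THF, 0 °C → rt
Reagents that add atoms: none
Why: Hydride reduction of a carboxylic acid to the primary alcohol with LiAlH4, to which the silyl ether and the alkene are inert; no stereocentre is affected.

**Step 6**
Reactants: 9 (2S)-2-[(1R,5R)-5-[(tert-butyldimethylsilyl)oxy]cyclopent-2-en-1-yl]-3-methylbutan-1-ol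
Product: 10 (2S)-2-[(1R,5S)-5-[(tert-butyldimethylsilyl)oxy]-4-oxocyclopent-2-en-1-yl]-3-methylbutanal
Conditions: CrO3, 3,5-dimethylpyrazole (excess), CH2Cl2, −20 °C
Reagents that add atoms: chromium trioxide, O=[Cr](=O)=O
Why: The CrO3–3,5‑dimethylpyrazole complex is a known reagent both for alcohol‑to‑aldehyde oxidation and for allylic oxidation of a ring CH2 to the enone (the methylene next to the alkene is the only allylic CH2), and its non‑basic medium should leave the α‑stereocentre of the new aldehyde intact.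

**Step 7**
Reactants: 11 prop-2-yn-1-ol; 12 4-methoxybenzyl chloride
Product: 13 1-methoxy-4-[(prop-2-yn-1-yloxy)methyl]benzene
Conditions: NaH, Bu4NI (cat.), THF, 0 °C → rt
Reagents that add atoms: none
Why: Williamson ether synthesis between the alkoxide of a primary alcohol and a benzylic chloride.

**Step 8**
Reactants: 13 1-methoxy-4-[(prop-2-yn-1-yloxy)methyl]benzene
Product: 14 1-methoxy-4-[(propa-1,2-dien-1-yloxy)methyl]benzene
Conditions: KOt‑Bu (0.3 equiv), THF, rt
Reagents that add atoms: none
Why: Base‑catalysed propargyl‑to‑allenyl ether isomerisation, which under catalytic KOt‑Bu stops at the alkoxyallene.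

**Step 9**
Reactants: 10 (2S)-2-[(1R,5S)-5-[(tert-butyldimethylsilyl)oxy]-4-oxocyclopent-2-en-1-yl]-3-methylbutanal; 14 1-methoxy-4-[(propa-1,2-dien-1-yloxy)methyl]benzene
Product: 16 (1S,3aR,5S,6S,7S,7aR)-1-[(tert-butyldimethylsilyl)oxy]-5-[(4-methoxyphenyl)methoxy]-4-methylidene-7-(propan-2-yl)-6-[(triisopropylsilyl)oxy]octahydro-2H-inden-2-one, via allylnickel enolate 15 (not isolated)
Conditions: Ni(COD)2 (15 mol %), PPh3 (30 mol %), i‑Pr3SiH (2 equiv), THF, 40 °C, slow addition of 14
Reagents that add atoms: triisopropylsilane, CC(C)[SiH](C(C)C)C(C)C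
Why: Proposed new method: oxidative cyclisation of the enone and the allene at zerovalent nickel joins the enone β‑carbon C3a to the central allene carbon (C4) on the α face, anti to the β‑oriented side chain on C7a and the β‑OTBS group on C1, and gives the allylnickel O‑enolate 15 of divalent nickel; its η1 form (nickel on the unsubstituted terminus) transfers the allyl group through the alkoxy‑bearing carbon C5 to the pendant aldehyde carbon C6, after which σ‑bond metathesis of the nickel alkoxide with i‑Pr3SiH and C–H reductive elimination from the enolate release 16 and zerovalent nickel. The closest known reactions are the nickel‑catalysed reductive coupling of enones with allenes and silanes (C–C bond at the central allene carbon through the same kind of allylnickel enolate) and nickel‑catalysed diene– or allene–aldehyde couplings in which an allylnickel adds to an aldehyde; interception of the enone–allene metallacycle by an internal aldehyde is the untested part. The first bond (C3a–C4) is intermolecular and closes no ring; the cyclohexane closes in the C5–C6 event, a 6‑exo‑trig attack of the allyl γ‑carbon on the aldehyde through a bicyclic chair–chair (Zimmerman–Traxler) transition state, and because its two anchoring bonds on the cyclopentanone are already trans the hydrindane is trans‑fused. C3a is controlled by the existing C7a and C1 stereocentres (anti addition); C6 by the closed transition state, in which the carbonyl oxygen must be axial (α) to bridge to nickel while the isopropyl group on C7 stays equatorial; C5 by the syn (E) position of the PMBO group in the allylnickel, which puts it equatorial in the nickel‑containing ring and therefore axial (β), trans to O‑6, on the new carbocycle. The step needs enone–allene coupling to outrun aldehyde–allene coupling (the electron‑poor enone binds zerovalent nickel more strongly, and 14 is kept dilute), allyl transfer through the oxygenated terminus (as in other γ‑alkoxyallyl metals, the metal sits on the CH2 terminus), and allyl transfer faster than silane capture of the allylnickel or C‑aldol closure of the enolate (which would give a strained bicyclo[2.2.1]heptanone).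

**Step 10**
Reactants: 16 (1S,3aR,5S,6S,7S,7aR)-1-[(tert-butyldimethylsilyl)oxy]-5-[(4-methoxyphenyl)methoxy]-4-methylidene-7-(propan-2-yl)-6-[(triisopropylsilyl)oxy]octahydro-2H-inden-2-one
Product: 17 (1S,3aR,5S,6S,7S,7aR)-1-hydroxy-5-[(4-methoxyphenyl)methoxy]-4-methylidene-7-(propan-2-yl)-6-[(triisopropylsilyl)oxy]octahydro-2H-inden-2-one
Conditions: HF·pyridine, pyridine, THF, 0 °C
Reagents that add atoms: none
Why: Fluoride desilylation that should discriminate the α‑keto secondary TBS ether (activated towards Si–O cleavage) from the bulkier, axial and flanked TIPS ether; the configuration at C1 is irrelevant after the next step.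

**Step 11**
Reactants: 17 (1S,3aR,5S,6S,7S,7aR)-1-hydroxy-5-[(4-methoxyphenyl)methoxy]-4-methylidene-7-(propan-2-yl)-6-[(triisopropylsilyl)oxy]octahydro-2H-inden-2-one
Product: 18 methyl 2-[(1R,2R,3S,4S,5S)-2-formyl-5-[(4-methoxyphenyl)methoxy]-6-methylidene-3-(propan-2-yl)-4-[(triisopropylsilyl)oxy]cyclohexyl]acetate
Conditions: Pb(OAc)4, MeOH–toluene (1:1), 0 °C
Reagents that add atoms: methanol, CO
Why: Criegee‑type cleavage of an α‑ketol by Pb(OAc)4 in methanol breaks C1–C2 and delivers C2 as the methyl ester and C1 as the aldehyde; the formyl group sits equatorial between two equatorial neighbours, so its α‑stereocentre (C7a) is already in its stable configuration.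

**Step 12**
Reactants: 18 methyl 2-[(1R,2R,3S,4S,5S)-2-formyl-5-[(4-methoxyphenyl)methoxy]-6-methylidene-3-(propan-2-yl)-4-[(triisopropylsilyl)oxy]cyclohexyl]acetate
Product: 19 methyl 2-[(1R,2R,3S,4S,5S)-2-ethynyl-5-[(4-methoxyphenyl)methoxy]-6-methylidene-3-(propan-2-yl)-4-[(triisopropylsilyl)oxy]cyclohexyl]acetate
Conditions: dimethyl (1-diazo-2-oxopropyl)phosphonate, K2CO3, MeOH, 0 °C → rt
Reagents that add atoms: dimethyl (1-diazo-2-oxopropyl)phosphonate, COP(=O)(OC)C(=[N+]=[N-])C(C)=O
Why: Seyferth–Gilbert homologation with the Ohira–Bestmann reagent converts the aldehyde into the terminal alkyne under carbonate conditions that a methyl ester in methanol survives; epimerisation at C7a is of no consequence because the equatorial isomer is the stable one.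

**Step 13**
Reactants: 19 methyl 2-[(1R,2R,3S,4S,5S)-2-ethynyl-5-[(4-methoxyphenyl)methoxy]-6-methylidene-3-(propan-2-yl)-4-[(triisopropylsilyl)oxy]cyclohexyl]acetate
Product: 20 2-[(1R,2R,3S,4S,5S)-2-ethynyl-5-[(4-methoxyphenyl)methoxy]-6-methylidene-3-(propan-2-yl)-4-[(triisopropylsilyl)oxy]cyclohexyl]acetaldehyde
Conditions: DIBAL‑H (1.1 equiv), CH2Cl2, −78 °C; Rochelle salt work‑up
Reagents that add atoms: none
Why: Partial reduction of the methyl ester by DIBAL‑H at −78 °C, stopped at the aldehyde stage because the tetrahedral aluminium adduct survives until work‑up; the alkyne and the ethers are inert.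

**Step 14**
Reactants: 20 2-[(1R,2R,3S,4S,5S)-2-ethynyl-5-[(4-methoxyphenyl)methoxy]-6-methylidene-3-(propan-2-yl)-4-[(triisopropylsilyl)oxy]cyclohexyl]acetaldehyde
Product: 21 (1Z,2R,3aR,5S,6S,7S,7aR)-1-ethylidene-5-[(4-methoxyphenyl)methoxy]-4-methylidene-7-(propan-2-yl)-6-[(triisopropylsilyl)oxy]octahydro-1H-inden-2-ol
Conditions: Ni(COD)2 (15 mol %), Me2Zn, THF, 0 °C; aq. NH4Cl
Reagents that add atoms: dimethylzinc, C[Zn]C
Why: Nickel‑catalysed alkylative cyclisation of an ynal with an organozinc (oxidative cyclisation of alkyne and aldehyde at zerovalent nickel, methyl transfer from zinc, reductive elimination), whose syn addition of C2 and CH3 across the alkyne fixes the Z‑ethylidene (CH3 cis to C2), while the metallacycle demands a C2–O bond close to the plane of the new alkene, which the twist imposed by the trans ring fusion allows only for the β (pseudo‑equatorial) oxygen.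

**Step 15**
Reactants: 21 (1Z,2R,3aR,5S,6S,7S,7aR)-1-ethylidene-5-[(4-methoxyphenyl)methoxy]-4-methylidene-7-(propan-2-yl)-6-[(triisopropylsilyl)oxy]octahydro-1H-inden-2-ol
Product: 22 (1Z,2S,3aR,5S,6S,7S,7aR)-1-ethylidene-5-[(4-methoxyphenyl)methoxy]-4-methylidene-7-(propan-2-yl)-6-[(triisopropylsilyl)oxy]octahydro-1H-inden-2-yl acetate
Conditions: AcOH, PPh3, DIAD, toluene, 0 °C → rt
Reagents that add atoms: acetic acid, CC(O)=O
Why: Mitsunobu esterification with acetic acid, an SN2 displacement of the activated alcohol with inversion that turns the β‑alcohol into the α‑acetate, helped by relief of the allylic 1,3‑strain between the in‑plane oxygen and the Z‑methyl and not diverted to SN2' because the C2–O bond lies near the nodal plane of the alkene.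

**Step 16**
Reactants: 22 (1Z,2S,3aR,5S,6S,7S,7aR)-1-ethylidene-5-[(4-methoxyphenyl)methoxy]-4-methylidene-7-(propan-2-yl)-6-[(triisopropylsilyl)oxy]octahydro-1H-inden-2-yl acetate
Product: 23 (1Z,2S,3aR,5S,6S,7S,7aR)-1-ethylidene-5-hydroxy-4-methylidene-7-(propan-2-yl)-6-[(triisopropylsilyl)oxy]octahydro-1H-inden-2-yl acetate
Conditions: DDQ, CH2Cl2–pH 7 buffer (10:1), 0 °C
Reagents that add atoms: none
Why: Oxidative cleavage of a 4‑methoxybenzyl ether by DDQ (benzylic hydride abstraction, then hydrolysis) in buffered medium, which should leave the silyl ether, the acetate and both alkenes untouched.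

**Step 17**
Reactants: 24 ethyl pent-2-ynoate
Product: 25 ethyl (2Z)-3-methylpent-2-enoate
Conditions: Me2CuLi, THF, −78 °C; NH4Cl quench at −78 °C
Reagents that add atoms: lithium dimethylcuprate, [Li+].C[Cu-]C
Why: syn‑Carbocupration (conjugate addition) of the Gilman reagent to the ynoate at −78 °C with cold protonation places the new methyl trans to the ester group and so gives the Z‑enoate stereospecifically.

**Step 18**
Reactants: 25 ethyl (2Z)-3-methylpent-2-enoate
Product: 26 (2Z)-3-methylpent-2-enoic acid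
Conditions: LiOH, THF–MeOH–H2O, rt; then dilute HCl
Reagents that add atoms: lithium hydroxide, [Li+].[OH-]
Why: Saponification of the ethyl ester with LiOH at room temperature, under which the β,β‑disubstituted enoate should keep its geometry.

**Step 19**
Reactants: 23 (1Z,2S,3aR,5S,6S,7S,7aR)-1-ethylidene-5-hydroxy-4-methylidene-7-(propan-2-yl)-6-[(triisopropylsilyl)oxy]octahydro-1H-inden-2-yl acetate; 26 (2Z)-3-methylpent-2-enoic acid
Product: 28 (1Z,2S,3aR,5S,6S,7S,7aR)-2-acetoxy-1-ethylidene-4-methylidene-7-(propan-2-yl)-6-[(triisopropylsilyl)oxy]octahydro-1H-inden-5-yl (2Z)-3-methylpent-2-enoate, via mixed anhydride 27 (not isolated)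
Conditions: 2,4,6-trichlorobenzoyl chloride, Et3N, THF, rt; then 23, DMAP, toluene, rt
Reagents that add atoms: 2,4,6-trichlorobenzoyl chloride, O=C(Cl)c1c(Cl)cc(Cl)cc1Cl (atoms of 27 only)
Why: Yamaguchi esterification, whose mixed anhydride acylates hindered secondary alcohols under mild DMAP catalysis with little opportunity for Z→E isomerisation of the enoyl unit.

**Step 20**
Reactants: 28 (1Z,2S,3aR,5S,6S,7S,7aR)-2-acetoxy-1-ethylidene-4-methylidene-7-(propan-2-yl)-6-[(triisopropylsilyl)oxy]octahydro-1H-inden-5-yl (2Z)-3-methylpent-2-enoate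
Product: 29 (1Z,2S,3aR,5S,6S,7S,7aR)-2-acetoxy-1-ethylidene-6-hydroxy-4-methylidene-7-(propan-2-yl)octahydro-1H-inden-5-yl (2Z)-3-methylpent-2-enoate
Conditions: HF·pyridine, pyridine, THF, 0 °C → rt
Reagents that add atoms: none
Why: Fluoride cleavage of the TIPS ether under buffered conditions that spare the acetate, the enoate and both alkenes; acyl migration from O‑5 to the trans‑diaxial O‑6 is geometrically disfavoured.

**Compound list**

1 | (1R,4S)-cis-4-acetoxycyclopent-2-en-1-ol | CC(=O)O[C@@H]1C=C[C@H](O)C1 | starting material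
2 | (1S,4R)-4-[(tert-butyldimethylsilyl)oxy]cyclopent-2-en-1-yl acetate | CC(=O)O[C@@H]1C=C[C@H](O[Si](C)(C)C(C)(C)C)C1 | intermediate
3 | (1S,4R)-4-[(tert-butyldimethylsilyl)oxy]cyclopent-2-en-1-ol | O[C@@H]1C=C[C@H](O[Si](C)(C)C(C)(C)C)C1 | intermediate
4 | 3-methylbutanoyl chloride | CC(C)CC(Cl)=O | starting material
5 | (1S,4R)-4-[(tert-butyldimethylsilyl)oxy]cyclopent-2-en-1-yl 3-methylbutanoate | CC(C)CC(=O)O[C@@H]1C=C[C@H](O[Si](C)(C)C(C)(C)C)C1 | intermediate
6 | (Z)-trimethylsilyl ketene acetal of 5 (isopropyl cis to OSiMe3) | CC(C)/C=C(\O[Si](C)(C)C)O[C@@H]1C=C[C@H](O[Si](C)(C)C(C)(C)C)C1 | intermediate (not isolated)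
7 | trimethylsilyl (2S)-2-[(1R,5R)-5-[(tert-butyldimethylsilyl)oxy]cyclopent-2-en-1-yl]-3-methylbutanoate | C1=CC[C@@H](O[Si](C)(C)C(C)(C)C)[C@H]1[C@H](C(C)C)C(=O)O[Si](C)(C)C | intermediate (not isolated)
8 | (2S)-2-[(1R,5R)-5-[(tert-butyldimethylsilyl)oxy]cyclopent-2-en-1-yl]-3-methylbutanoic acid | C1=CC[C@@H](O[Si](C)(C)C(C)(C)C)[C@H]1[C@H](C(C)C)C(O)=O | intermediate
9 | (2S)-2-[(1R,5R)-5-[(tert-butyldimethylsilyl)oxy]cyclopent-2-en-1-yl]-3-methylbutan-1-ol | C1=CC[C@@H](O[Si](C)(C)C(C)(C)C)[C@H]1[C@H](C(C)C)CO | intermediate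
10 | (2S)-2-[(1R,5S)-5-[(tert-butyldimethylsilyl)oxy]-4-oxocyclopent-2-en-1-yl]-3-methylbutanal | C1=CC(=O)[C@@H](O[Si](C)(C)C(C)(C)C)[C@H]1[C@H](C(C)C)C=O | intermediate
11 | prop-2-yn-1-ol | C#CCO | starting material
12 | 4-methoxybenzyl chloride | COc1ccc(CCl)cc1 | starting material
13 | 1-methoxy-4-[(prop-2-yn-1-yloxy)methyl]benzene | C#CCOCc1ccc(OC)cc1 | intermediate
14 | 1-methoxy-4-[(propa-1,2-dien-1-yloxy)methyl]benzene | C=C=COCc1ccc(OC)cc1 | intermediate
15 | allylnickel enolate: seven‑membered nickelacycle, divalent nickel bound to the C2 enolate oxygen and to the allyl CH2 (drawn η1; the η3 form and the PPh3 ligand are not drawn), PMBO group trans to CH2Ni | [Ni]1C/C(=C/OCc3ccc(OC)cc3)[C@@H]2C=C(O1)[C@@H](O[Si](C)(C)C(C)(C)C)[C@H]2[C@H](C(C)C)C=O | intermediate (not isolated)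
16 | (1S,3aR,5S,6S,7S,7aR)-1-[(tert-butyldimethylsilyl)oxy]-5-[(4-methoxyphenyl)methoxy]-4-methylidene-7-(propan-2-yl)-6-[(triisopropylsilyl)oxy]octahydro-2H-inden-2-one | C=C1[C@@H]2CC(=O)[C@@H](O[Si](C)(C)C(C)(C)C)[C@H]2[C@H](C(C)C)[C@H](O[Si](C(C)C)(C(C)C)C(C)C)[C@H]1OCc3ccc(OC)cc3 | intermediate
17 | (1S,3aR,5S,6S,7S,7aR)-1-hydroxy-5-[(4-methoxyphenyl)methoxy]-4-methylidene-7-(propan-2-yl)-6-[(triisopropylsilyl)oxy]octahydro-2H-inden-2-one | C=C1[C@@H]2CC(=O)[C@@H](O)[C@H]2[C@H](C(C)C)[C@H](O[Si](C(C)C)(C(C)C)C(C)C)[C@H]1OCc3ccc(OC)cc3 | intermediate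
18 | methyl 2-[(1R,2R,3S,4S,5S)-2-formyl-5-[(4-methoxyphenyl)methoxy]-6-methylidene-3-(propan-2-yl)-4-[(triisopropylsilyl)oxy]cyclohexyl]acetate | C=C1[C@H](CC(=O)OC)[C@@H](C=O)[C@H](C(C)C)[C@H](O[Si](C(C)C)(C(C)C)C(C)C)[C@H]1OCc3ccc(OC)cc3 | intermediate
19 | methyl 2-[(1R,2R,3S,4S,5S)-2-ethynyl-5-[(4-methoxyphenyl)methoxy]-6-methylidene-3-(propan-2-yl)-4-[(triisopropylsilyl)oxy]cyclohexyl]acetate | C=C1[C@H](CC(=O)OC)[C@@H](C#C)[C@H](C(C)C)[C@H](O[Si](C(C)C)(C(C)C)C(C)C)[C@H]1OCc3ccc(OC)cc3 | intermediate
20 | 2-[(1R,2R,3S,4S,5S)-2-ethynyl-5-[(4-methoxyphenyl)methoxy]-6-methylidene-3-(propan-2-yl)-4-[(triisopropylsilyl)oxy]cyclohexyl]acetaldehyde | C=C1[C@H](CC=O)[C@@H](C#C)[C@H](C(C)C)[C@H](O[Si](C(C)C)(C(C)C)C(C)C)[C@H]1OCc3ccc(OC)cc3 | intermediate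
21 | (1Z,2R,3aR,5S,6S,7S,7aR)-1-ethylidene-5-[(4-methoxyphenyl)methoxy]-4-methylidene-7-(propan-2-yl)-6-[(triisopropylsilyl)oxy]octahydro-1H-inden-2-ol | C=C1[C@@H]2C[C@@H](O)/C(=C\C)[C@H]2[C@H](C(C)C)[C@H](O[Si](C(C)C)(C(C)C)C(C)C)[C@H]1OCc3ccc(OC)cc3 | intermediate
22 | (1Z,2S,3aR,5S,6S,7S,7aR)-1-ethylidene-5-[(4-methoxyphenyl)methoxy]-4-methylidene-7-(propan-2-yl)-6-[(triisopropylsilyl)oxy]octahydro-1H-inden-2-yl acetate | C=C1[C@@H]2C[C@H](OC(C)=O)/C(=C\C)[C@H]2[C@H](C(C)C)[C@H](O[Si](C(C)C)(C(C)C)C(C)C)[C@H]1OCc3ccc(OC)cc3 | intermediate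
23 | (1Z,2S,3aR,5S,6S,7S,7aR)-1-ethylidene-5-hydroxy-4-methylidene-7-(propan-2-yl)-6-[(triisopropylsilyl)oxy]octahydro-1H-inden-2-yl acetate | C=C1[C@@H]2C[C@H](OC(C)=O)/C(=C\C)[C@H]2[C@H](C(C)C)[C@H](O[Si](C(C)C)(C(C)C)C(C)C)[C@H]1O | intermediate
24 | ethyl pent-2-ynoate | CCC#CC(=O)OCC | starting material
25 | ethyl (2Z)-3-methylpent-2-enoate | CCOC(=O)/C=C(/C)CC | intermediate
26 | (2Z)-3-methylpent-2-enoic acid | OC(=O)/C=C(/C)CC | intermediate
27 | (2Z)-3-methylpent-2-enoic 2,4,6-trichlorobenzoic anhydride | O=C(/C=C(/C)CC)OC(=O)c1c(Cl)cc(Cl)cc1Cl | intermediate (not isolated)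
28 | (1Z,2S,3aR,5S,6S,7S,7aR)-2-acetoxy-1-ethylidene-4-methylidene-7-(propan-2-yl)-6-[(triisopropylsilyl)oxy]octahydro-1H-inden-5-yl (2Z)-3-methylpent-2-enoate | C=C1[C@@H]2C[C@H](OC(C)=O)/C(=C\C)[C@H]2[C@H](C(C)C)[C@H](O[Si](C(C)C)(C(C)C)C(C)C)[C@H]1OC(=O)/C=C(/C)CC | intermediate
29 | (1Z,2S,3aR,5S,6S,7S,7aR)-2-acetoxy-1-ethylidene-6-hydroxy-4-methylidene-7-(propan-2-yl)octahydro-1H-inden-5-yl (2Z)-3-methylpent-2-enoate | C=C1[C@@H]2C[C@H](OC(C)=O)/C(=C\C)[C@H]2[C@H](C(C)C)[C@H](O)[C@H]1OC(=O)/C=C(/C)CC | target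

**Count and risks**

Total steps: 20. Longest linear sequence: 16 (steps 1–6, 9–16, 19, 20).

Steps most likely to fail:

1. Step 9 (proposed new method). The allene may couple with the aldehyde or with itself instead of with the enone. The allylnickel may be captured by the silane before it reaches the aldehyde, giving simple reductive coupling. The alkoxy group may react from the anti position and give the C5 epimer. The fallback sets out from 10 and returns at 16, keeping the order "intermolecular C3a–C4 bond first, ring closure at C5–C6 second" that secures the trans fusion. Rhodium‑catalysed 1,4‑addition of trimethyl[2-(4,4,5,5-tetramethyl-1,3,2-dioxaborolan-2-yl)prop-2-en-1-yl]silane ([Rh(cod)OH]2, dioxane–H2O) to 10, anti to the two β substituents, should give the allylsilane aldehyde F1. Intramolecular Hosomi–Sakurai allylation (BF3·OEt2, CH2Cl2, −78 °C) should close the six‑membered ring to the homoallylic alcohol F2, with the exocyclic methylene formed from the CH2Si carbon and C5 still a CH2. Silylation (TIPSOTf, 2,6‑lutidine) gives the TIPS ether F3. Allylic hydroxylation of the methylenecyclohexane (SeO2 cat., t‑BuOOH, CH2Cl2), which prefers the ring CH2 over the ring‑fusion CH and delivers the axial alcohol, gives the C5 alcohol F4. 4‑Methoxybenzyl trichloroacetimidate with La(OTf)3 (cat.) then gives 16.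

2. Step 15. Ionisation of the strained allylic carbinol may lead to SN2' attack or elimination instead of clean inversion; the same fallback also covers poor facial selectivity at C2 in step 14. It sets out from 21 and returns at 22. MnO2 (CH2Cl2) oxidises the allylic alcohol to the Z‑enone F5. Corey–Bakshi–Shibata reduction with the (R)‑methyl oxazaborolidine and catecholborane (toluene, −78 °C), with the alkylidene carbon acting as the large group, should give the α‑alcohol F6 under reagent control. Acetylation (Ac2O, pyridine, DMAP) gives 22.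

3. Step 6. Long exposure to the chromium reagent may over‑oxidise the new aldehyde, oxidise the other allylic terminus (transposed enone) or epimerise the centre α to the aldehyde. The fallback sets out from 9, returns at 10 and decouples the two oxidations. TESCl/imidazole gives the primary TES ether F7. Allylic oxidation with Rh2(cap)4 (cat.) and t‑BuOOH (K2CO3, CH2Cl2) gives the enone TES ether F8. Swern oxidation ((COCl)2, DMSO, Et3N, −78 °C → −30 °C), which oxidises primary TES ethers directly to aldehydes in the presence of the secondary TBS ether, gives 10.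

**Further compounds**

F1 | step 9 | allylsilane aldehyde: 10 carrying a 3-(trimethylsilyl)prop-1-en-2-yl group on the former enone β‑carbon, trans to the side chain (cyclopentanone) | C=C(C[Si](C)(C)C)[C@@H]1CC(=O)[C@@H](O[Si](C)(C)C(C)(C)C)[C@H]1[C@H](C(C)C)C=O
F2 | step 9 | homoallylic alcohol: 1β-[(tert-butyldimethylsilyl)oxy]-6α-hydroxy-4-methylidene-7α-(propan-2-yl)-trans-octahydro-2H-inden-2-one | C=C1[C@@H]2CC(=O)[C@@H](O[Si](C)(C)C(C)(C)C)[C@H]2[C@H](C(C)C)[C@H](O)C1
F3 | step 9 | TIPS ether of F2 | C=C1[C@@H]2CC(=O)[C@@H](O[Si](C)(C)C(C)(C)C)[C@H]2[C@H](C(C)C)[C@H](O[Si](C(C)C)(C(C)C)C(C)C)C1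
F4 | step 9 | C5 alcohol: 16 with 5β-OH in place of the 4-methoxybenzyl ether | C=C1[C@@H]2CC(=O)[C@@H](O[Si](C)(C)C(C)(C)C)[C@H]2[C@H](C(C)C)[C@H](O[Si](C(C)C)(C(C)C)C(C)C)[C@H]1O
F5 | step 15 | Z‑enone: (1Z,3aR,5S,6S,7S,7aR)-1-ethylidene-5-[(4-methoxyphenyl)methoxy]-4-methylidene-7-(propan-2-yl)-6-[(triisopropylsilyl)oxy]octahydro-2H-inden-2-one | C=C1[C@@H]2CC(=O)/C(=C\C)[C@H]2[C@H](C(C)C)[C@H](O[Si](C(C)C)(C(C)C)C(C)C)[C@H]1OCc3ccc(OC)cc3
F6 | step 15 | α‑alcohol: the (2S) epimer of 21 | C=C1[C@@H]2C[C@H](O)/C(=C\C)[C@H]2[C@H](C(C)C)[C@H](O[Si](C(C)C)(C(C)C)C(C)C)[C@H]1OCc3ccc(OC)cc3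
F7 | step 6 | primary triethylsilyl ether of 9 | C1=CC[C@@H](O[Si](C)(C)C(C)(C)C)[C@H]1[C@H](C(C)C)CO[Si](CC)(CC)CC
F8 | step 6 | enone triethylsilyl ether: 4-oxocyclopent-2-enyl analogue of F7 | C1=CC(=O)[C@@H](O[Si](C)(C)C(C)(C)C)[C@H]1[C@H](C(C)C)CO[Si](CC)(CC)CC
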